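**East plateau.** The east run stood level from 1.50 h on, at a mean product sum of 49.7 % of the substrates charged, so I started your quick number there.

| flask | left-handed substrate | right-handed substrate | partner | free catalyst | remark | time |
|---|---|---|---|---|---|---|
| south | 21 mM | 21 mM | 23.1 mM | 0.55 mM | run made earlier |  |
| east | 21 mM | 21 mM | 23.1 mM | 2.2 mM | run made earlier |  |
| flask | 21 mM | 21 mM | 23.1 mM | 1.1 mM |  | 3.0 h |

| run | time / h | left-handed product / % | right-handed product / % |
|---|---|---|---|
| south | 0.200 | 6 | 2 |
| south | 0.500 | 8 | 7 |
| south | 1.00 | 11 | 10 |
| south | 1.50 | 14 | 14 |
| south | 2.00 | 15 | 13 |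
| south | 3.00 | 15 | 17 |
| south | 4.00 | 16 | 16 |
| east | 0.250 | 17 | 11 |
| east | 0.417 | 18 | 14 |
| east | 0.667 | 19 | 17 |
| east | 1.00 | 18 | 20 |
| east | 1.50 | 24 | 26 |
| east | 2.50 | 23 | 26 |
| east | 4.00 | 25 | 25 |

(readings scatter by 2 percentage points)

- free catalyst is single-handed; left-handed substrate and right-handed substrate are mirror images of each other, charged as a racemate, each of them at the stated concentration
- an excess is the difference of the two amounts in percent of their sum
- an excess is below zero if the other one leads

1. excess of left-handed product over right-handed product in the product at 10 min
2. excess of left-handed product over right-handed product in the product at 3.0 h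
3. part of the left-handed substrate and right-handed substrate charged together that has reacted at 3.0 h

**Partner odds.** I counted one partner per product. The partner is then the limiting reagent, with a charge smaller than the two substrates together, and it allows 55.0 % of them to react. I took the east shortfall below that as partner lost elsewhere. East thus read 9.31 for the partner odds: the fraction of the partner charge made into product over the fraction lost. I assumed the odds steady during a run and proportional to catalyst. I set south aside: with each reading scattered by 2 percentage points, its sum going from 28.0 % at 2.00 h to 32.0 % at 3.00 h did not tell me whether it had stopped.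

**My reckoning.** The flask has half the east catalyst, so its odds came to 4.66 and its product sum at the stop to 45.3 %, which I committed to as my estimate of the part reacted at 3.0 h. On the excesses I had nothing to add to yours.

**Your forecast.** It gave an excess of 35 % at 10 min and 0 % at 3.0 h, with 41 % reacted, reading the catalyst effect as “roughly a square-root dependence”.

**The result.** The flask gave an excess of 51.6 % at 10 min and 0.437 % at 3.0 h, with 46.2 % reacted, under these steps:

    free catalyst + left-handed substrate ⇌ catalyst intermediate A (K = 710 /M, k = 63.4 /M/s)
    free catalyst + right-handed substrate ⇌ catalyst intermediate B (K = 93.0 /M, k = 83.0 /M/s)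
    partner + catalyst intermediate A → free catalyst + left-handed product (k = 0.291 /M/s)
    partner + catalyst intermediate B → free catalyst + right-handed product (k = 0.139 /M/s)
    left-handed product ⇌ right-handed product (k = 8.98 × 10⁻⁴ /s)
    partner → decomposed reagent (k = 4.95 × 10⁻⁵ /s)

The lost partner was decomposed reagent, and at 3.00 h the flask's odds stood at 5.16 against my 4.66. The neighbour with 0.44 mM of free catalyst scales to odds of 1.86. With 19 % of its partner still unused at 3.00 h, that reckons to a product sum of 29.1 %. The neighbour's product sum stood at 30.6 %.

All runs stem from a simulated flask on assumed constants, noise included.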